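**Retrosynthetic overview**
1. Target 27 ⇒ aldehyde–phosphonate 26. The 14-membered ring is closed last by a Z-selective intramolecular Horner–Wadsworth–Emmons reaction (C1=C2); the oxirane (C5–C6) is formed before it by reagent-controlled epoxidation of the C5=C6–C7=C8 diene.
2. The C11 ester comes from the C10 propargylic alcohol by hydroxyl-directed trans-hydrostannation and methoxycarbonylation.
3. Key step at C7: C7–C8 and C6–C7 are made by two successive boron-to-carbon 1,2-shifts (1,2-metallate rearrangements) on a carbon that comes from CH2Cl2. The resulting bis-allylic boronate allylborates ynal 15 (C9–C10), which transfers the C7 chirality to C10 and fixes the C7=C8 geometry.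
4. Building blocks: vinyl iodide 4 (from glycidyl ether 1, acetylide, Me3Al), chloroallyl boronate 9 (from bromide 5, CH2Cl2), ynal 15 (from methyl bromoacetate 10, 4-bromobut-1-yne 12, DMF).

Assumption: (R)-PMB glycidyl ether 1 and bromide 5 are bought as such, and PMB counts as a protecting group.
Numbering used for the ring of 27: C1 (CO2Me) = C2, C3 (OAc), C4, C5 (Me, epoxide), C6 (epoxide), C7 = C8 (iPr), C9, C10 (OAc), C11 (CO2Me) = C12, C13, C14. The phosphonate-bearing carbon of 13–26 is a 1:1 epimer mixture that disappears in step 15.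

**Step 1**
Reactants: 1 (R)-2-{[(4-methoxybenzyl)oxy]methyl}oxirane
Product: 2 (2R)-1-[(4-methoxybenzyl)oxy]pent-4-yn-2-ol
Conditions: LiC≡CH·H2NCH2CH2NH2, DMSO, 0 °C → rt; H2O
Reagents that add atoms: lithium acetylide–ethylenediamine complex [Li]C#C.NCCN
Why: SN2 opening of the terminal epoxide at CH2 by the acetylide leaves the carbinol centre (later C3, R) untouched.

**Step 2**
Reactants: 2 (2R)-1-[(4-methoxybenzyl)oxy]pent-4-yn-2-ol
Product: 4 (2R,4E)-5-iodo-1-[(4-methoxybenzyl)oxy]-4-methylpent-4-en-2-ol, via alkenylalane 3 (not isolated)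
Conditions: Me3Al (3 equiv), Cp2ZrCl2 (25 mol%), CH2Cl2, 0 °C → rt; I2, THF, −30 °C; aq. K2CO3/Rochelle salt
Reagents that add atoms: trimethylaluminium C[Al](C)C; iodine II
Why: Zr-catalysed syn-carboalumination (Negishi) puts Me on the internal carbon and Al on the terminus, and iodination with retention gives the E-iodide (the future trans-epoxide geometry).

**Step 3**
Reactants: 5 2-bromo-3-methylbut-1-ene
Product: 7 4,4,5,5-tetramethyl-2-(3-methylbut-1-en-2-yl)-1,3,2-dioxaborolane, via Grignard reagent 6 (not isolated)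
Conditions: Mg, THF, rt; iPrOBpin, −78 °C → rt; aq. NH4Cl
Reagents that add atoms: 2-isopropoxy-4,4,5,5-tetramethyl-1,3,2-dioxaborolane CC(C)OB1OC(C)(C)C(C)(C)O1
Why: Borylation of an alkenyl Grignard reagent with an alkoxyboronate is a standard route to alkenyl pinacol boronates.

**Step 4**
Reactants: 7 4,4,5,5-tetramethyl-2-(3-methylbut-1-en-2-yl)-1,3,2-dioxaborolane
Product: 9 2-[(1R)-1-chloro-3-methyl-2-methylidenebutyl]-4,4,5,5-tetramethyl-1,3,2-dioxaborolane, via dichloromethyl ate complex 8 (not isolated)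
Conditions: CH2Cl2, n-BuLi, THF, −100 °C; chiral Li-isothiourea-boronate catalyst (10 mol%), −95 → −60 °C; cold aq. NH4Cl
Reagents that add atoms: dichloromethane ClCCl
Why: Proposed new method: LiCHCl2 adds to boron to give the achiral ate complex 8, and a chiral lithium isothiourea-boronate Lewis acid (enantiomer chosen to give R) binds a pinacol oxygen and pulls off one of the two enantiotopic chlorides, so that the alkenyl carbon migrates from boron to carbon anti to that chloride (1,2-metallate shift) and sets C7; the closest known reaction type is the Matteson homologation, auxiliary-controlled with chiral diols or catalysed enantioselectively for primary-alkyl pinacol boronates, and the new element is the sp2 migrating group, whose faster uncatalysed shift is suppressed at −95 °C.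

**Step 5**
Reactants: 10 methyl bromoacetate
Product: 11 methyl 2-(diphenoxyphosphoryl)acetate
Conditions: (PhO)2P(O)H, Et3N, CH2Cl2, 0 °C → rt
Reagents that add atoms: diphenyl phosphite O=[PH](Oc1ccccc1)Oc1ccccc1
Why: Michaelis–Becker-type P-alkylation of the phosphite by the α-bromo ester gives the Ando-type (Z-selective) phosphonoacetate.

**Step 6**
Reactants: 11 methyl 2-(diphenoxyphosphoryl)acetate; 12 4-bromobut-1-yne
Product: 13 methyl 2-(diphenoxyphosphoryl)hex-5-ynoate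
Conditions: NaH, DMSO, rt (11 in 1.5-fold excess)
Reagents that add atoms: none
Why: C-alkylation of the stabilised phosphonoacetate anion with a primary bromide, with excess 11 to suppress dialkylation.

**Step 7**
Reactants: 13 methyl 2-(diphenoxyphosphoryl)hex-5-ynoate
Product: 15 methyl 2-(diphenoxyphosphoryl)-7-oxohept-5-ynoate, via dilithio species 14 (not isolated)
Conditions: LDA (2.2 equiv), THF, −78 °C; DMF; inverse quench into aq. KH2PO4
Reagents that add atoms: N,N-dimethylformamide CN(C)C=O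
Why: In the dianion the acetylide is the more reactive carbanion and is formylated by DMF, and the buffered inverse quench releases the ynal without self-olefination.

**Step 8**
Reactants: 4 (2R,4E)-5-iodo-1-[(4-methoxybenzyl)oxy]-4-methylpent-4-en-2-ol; 9 2-[(1R)-1-chloro-3-methyl-2-methylidenebutyl]-4,4,5,5-tetramethyl-1,3,2-dioxaborolane; 15 methyl 2-(diphenoxyphosphoryl)-7-oxohept-5-ynoate
Product: 20 methyl (7R,9E,11E,14R)-2-(diphenoxyphosphoryl)-7-hydroxy-15-[(4-methoxybenzyl)oxy]-12-methyl-9-(propan-2-yl)-14-[(trimethylsilyl)oxy]pentadeca-9,11-dien-5-ynoate, via TMS ether 16 (not isolated), via alkenyllithium 17 (not isolated), via boron ate complex 18 (not isolated), via bis-allylic boronate 19 (not isolated)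
Conditions: TMSCl, Et3N, Et2O, 0 °C, filter; t-BuLi (2.05 equiv), −78 °C; 9, THF, −78 → 0 °C; 15, −78 → 0 °C; aq. NaHCO3
Reagents that add atoms: chlorotrimethylsilane C[Si](C)(C)Cl
Why: I–Li exchange with retention gives 17, which adds to boron of 9, and the alkenyl carbon then migrates from boron to C7 with inversion and loss of chloride (Matteson-type 1,2-metallate shift) to give (R)-19, whose allylboration of ynal 15 through a chair transition state (alkynyl equatorial, C6-alkenyl pseudo-axial to avoid A(1,2) strain with isopropyl, attack through the unsubstituted CH2 terminus) forms C9–C10, sets C10 (R) by chirality transfer from C7 and gives C7=C8 with C6 cis to C9.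

**Step 9**
Reactants: 20 (as above)
Product: 21 methyl (5Z,7R,9E,11E,14R)-2-(diphenoxyphosphoryl)-7-hydroxy-15-[(4-methoxybenzyl)oxy]-12-methyl-9-(propan-2-yl)-6-(tributylstannyl)-14-[(trimethylsilyl)oxy]pentadeca-5,9,11-trienoate
Conditions: [Cp*RuCl]4 (2.5 mol%), Bu3SnH (1.15 equiv), CH2Cl2, rt
Reagents that add atoms: tributyltin hydride CCCC[SnH](CCCC)CCCC
Why: Ruthenium-catalysed hydroxyl-directed trans-hydrostannation places tin on the alkyne carbon next to the carbinol (C11) and H trans to it on C12, which fixes the C11=C12 geometry.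

**Step 10**
Reactants: 21 (as above)
Product: 22 methyl (5Z,7R,9E,11E,14R)-2-(diphenoxyphosphoryl)-7,14-dihydroxy-6-(methoxycarbonyl)-15-[(4-methoxybenzyl)oxy]-12-methyl-9-(propan-2-yl)pentadeca-5,9,11-trienoate
Conditions: Pd(OAc)2 (10 mol%), Ph3As (20 mol%), 1,4-benzoquinone (1.5 equiv), TFA (20 mol%), CO (1 atm), MeOH, rt
Reagents that add atoms: carbon monoxide [C-]#[O+]; methanol CO
Why: Hydroxyl-assisted oxidative Pd(II) methoxycarbonylation of the alkenylstannane replaces Sn by CO2Me with retention (ester cis to C13), and the acidic methanol also removes the TMS ether.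

**Step 11**
Reactants: 22 (as above)
Product: 23 methyl (5Z,7R,9E,11E,14R)-7,14-diacetoxy-2-(diphenoxyphosphoryl)-6-(methoxycarbonyl)-15-[(4-methoxybenzyl)oxy]-12-methyl-9-(propan-2-yl)pentadeca-5,9,11-trienoate
Conditions: Ac2O, pyridine, CH2Cl2, rt
Reagents that add atoms: acetic anhydride CC(=O)OC(C)=O
Why: Acetylation of both secondary alcohols without DMAP, so that the new allylic acetate at C10 does not undergo SN2′ transposition.

**Step 12**
Reactants: 23 (as above)
Product: 24 methyl (5Z,7R,9E,11S,12S,14R)-7,14-diacetoxy-2-(diphenoxyphosphoryl)-11,12-epoxy-6-(methoxycarbonyl)-15-[(4-methoxybenzyl)oxy]-12-methyl-9-(propan-2-yl)pentadeca-5,9-dienoate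
Conditions: ent-Shi ketone (L-fructose-derived, 30 mol%), Oxone, K2CO3, Bu4NHSO4, MeCN/DMM–aq. borate buffer, 0 °C
Reagents that add atoms: potassium peroxymonosulfate (Oxone) [K+].[O-]S(=O)(=O)OO
Why: Shi epoxidation by the chiral dioxirane attacks the less hindered, methyl-bearing E-trisubstituted alkene of the diene (the isopropyl-bearing alkene and both enoates are slower) through the spiro transition state, and the L-fructose-derived ketone delivers the (5S,6S) epoxide in ring numbering.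

**Step 13**
Reactants: 24 (as above)
Product: 25 methyl (5Z,7R,9E,11S,12S,14R)-7,14-diacetoxy-2-(diphenoxyphosphoryl)-11,12-epoxy-15-hydroxy-6-(methoxycarbonyl)-12-methyl-9-(propan-2-yl)pentadeca-5,9-dienoate
Conditions: DDQ (1.3 equiv), CH2Cl2/pH 7 buffer, 0 °C
Reagents that add atoms: none
Why: Oxidative PMB cleavage under neutral conditions spares the vinyl epoxide and acetates and, without base, avoids 1,2-acetyl migration.

**Step 14**
Reactants: 25 (as above)
Product: 26 methyl (5Z,7R,9E,11S,12S,14R)-7,14-diacetoxy-2-(diphenoxyphosphoryl)-11,12-epoxy-6-(methoxycarbonyl)-12-methyl-15-oxo-9-(propan-2-yl)pentadeca-5,9-dienoate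
Conditions: Dess–Martin periodinane (1.3 equiv), pyridine, CH2Cl2, 0 °C; used crude
Reagents that add atoms: none
Why: Buffered Dess–Martin oxidation gives the α-acetoxy aldehyde without epimerising C3 or opening the epoxide.

**Step 15**
Reactants: 26 (as above)
Product: 27 dimethyl (1Z,3R,5S,6S,7E,10R,11Z)-3,10-diacetoxy-5,6-epoxy-5-methyl-8-(propan-2-yl)cyclotetradeca-1,7,11-triene-1,11-dicarboxylate (CNP0359666.2)
Conditions: NaI (5 equiv), DBU (1.5 equiv), THF, 1 mM (syringe pump), 0 °C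
Reagents that add atoms: none
Why: Intramolecular Horner–Wadsworth–Emmons olefination with the diaryl (Ando-type) phosphonate eliminates fast from the kinetic adduct and gives the Z-enoate (ester cis to C3), and the mild NaI/DBU base keeps the α-acetoxy aldehyde centre intact.

**Compound list**
1 | (R)-2-{[(4-methoxybenzyl)oxy]methyl}oxirane | COc1ccc(COC[C@H]2CO2)cc1 | starting material
2 | (2R)-1-[(4-methoxybenzyl)oxy]pent-4-yn-2-ol | COc1ccc(COC[C@H](O)CC#C)cc1 | intermediate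
3 | (E)-alkenyl(dimethyl)alane dimethylaluminium alkoxide derived from 2 | COc1ccc(COC[C@H](O[Al](C)C)C/C(C)=C/[Al](C)C)cc1 | intermediate
4 | (2R,4E)-5-iodo-1-[(4-methoxybenzyl)oxy]-4-methylpent-4-en-2-ol | COc1ccc(COC[C@H](O)C/C(C)=C/I)cc1 | intermediate
5 | 2-bromo-3-methylbut-1-ene | C=C(Br)C(C)C | starting material
6 | (3-methylbut-1-en-2-yl)magnesium bromide | C=C([Mg]Br)C(C)C | intermediate
7 | 4,4,5,5-tetramethyl-2-(3-methylbut-1-en-2-yl)-1,3,2-dioxaborolane | C=C(C(C)C)B1OC(C)(C)C(C)(C)O1 | intermediate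
8 | lithium (dichloromethyl)(3-methylbut-1-en-2-yl)(pinacolato)borate | [Li+].C=C(C(C)C)[B-]1(C(Cl)Cl)OC(C)(C)C(C)(C)O1 | intermediate
9 | 2-[(1R)-1-chloro-3-methyl-2-methylidenebutyl]-4,4,5,5-tetramethyl-1,3,2-dioxaborolane | C=C(C(C)C)[C@H](Cl)B1OC(C)(C)C(C)(C)O1 | intermediate
10 | methyl bromoacetate | COC(=O)CBr | starting material
11 | methyl 2-(diphenoxyphosphoryl)acetate | COC(=O)CP(=O)(Oc1ccccc1)Oc1ccccc1 | intermediate
12 | 4-bromobut-1-yne | C#CCCBr | starting material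
13 | methyl 2-(diphenoxyphosphoryl)hex-5-ynoate (racemic) | COC(=O)C(CCC#C)P(=O)(Oc1ccccc1)Oc1ccccc1 | intermediate
14 | 2,6-dilithio derivative of 13 | [Li]C#CCCC([Li])(C(=O)OC)P(=O)(Oc1ccccc1)Oc1ccccc1 | intermediate
15 | methyl 2-(diphenoxyphosphoryl)-7-oxohept-5-ynoate (racemic) | COC(=O)C(CCC#CC=O)P(=O)(Oc1ccccc1)Oc1ccccc1 | intermediate
16 | {[(2R,4E)-5-iodo-1-[(4-methoxybenzyl)oxy]-4-methylpent-4-en-2-yl]oxy}(trimethyl)silane | COc1ccc(COC[C@H](O[Si](C)(C)C)C/C(C)=C/I)cc1 | intermediate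
17 | [(1E,4R)-5-[(4-methoxybenzyl)oxy]-2-methyl-4-[(trimethylsilyl)oxy]pent-1-en-1-yl]lithium | COc1ccc(COC[C@H](O[Si](C)(C)C)C/C(C)=C/[Li])cc1 | intermediate
18 | lithium [(1R)-1-chloro-3-methyl-2-methylidenebutyl][(1E,4R)-5-[(4-methoxybenzyl)oxy]-2-methyl-4-[(trimethylsilyl)oxy]pent-1-en-1-yl](pinacolato)borate | [Li+].COc1ccc(COC[C@H](O[Si](C)(C)C)C/C(C)=C/[B-]2([C@@H](Cl)C(=C)C(C)C)OC(C)(C)C(C)(C)O2)cc1 | intermediate
19 | 2-[(3R,4E,7R)-8-[(4-methoxybenzyl)oxy]-5-methyl-2-(propan-2-yl)-7-[(trimethylsilyl)oxy]octa-1,4-dien-3-yl]-4,4,5,5-tetramethyl-1,3,2-dioxaborolane | COc1ccc(COC[C@H](O[Si](C)(C)C)C/C(C)=C/[C@@H](B2OC(C)(C)C(C)(C)O2)C(=C)C(C)C)cc1 | intermediate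
20 | methyl (7R,9E,11E,14R)-2-(diphenoxyphosphoryl)-7-hydroxy-15-[(4-methoxybenzyl)oxy]-12-methyl-9-(propan-2-yl)-14-[(trimethylsilyl)oxy]pentadeca-9,11-dien-5-ynoate | COc1ccc(COC[C@H](O[Si](C)(C)C)C/C(C)=C/C=C(/C(C)C)C[C@@H](O)C#CCCC(P(=O)(Oc2ccccc2)Oc2ccccc2)C(=O)OC)cc1 | intermediate
21 | methyl (5Z,7R,9E,11E,14R)-2-(diphenoxyphosphoryl)-7-hydroxy-15-[(4-methoxybenzyl)oxy]-12-methyl-9-(propan-2-yl)-6-(tributylstannyl)-14-[(trimethylsilyl)oxy]pentadeca-5,9,11-trienoate | COc1ccc(COC[C@H](O[Si](C)(C)C)C/C(C)=C/C=C(/C(C)C)C[C@@H](O)/C(=C/CCC(P(=O)(Oc2ccccc2)Oc2ccccc2)C(=O)OC)[Sn](CCCC)(CCCC)CCCC)cc1 | intermediate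
22 | methyl (5Z,7R,9E,11E,14R)-2-(diphenoxyphosphoryl)-7,14-dihydroxy-6-(methoxycarbonyl)-15-[(4-methoxybenzyl)oxy]-12-methyl-9-(propan-2-yl)pentadeca-5,9,11-trienoate | COc1ccc(COC[C@H](O)C/C(C)=C/C=C(/C(C)C)C[C@@H](O)/C(C(=O)OC)=C/CCC(P(=O)(Oc2ccccc2)Oc2ccccc2)C(=O)OC)cc1 | intermediate
23 | methyl (5Z,7R,9E,11E,14R)-7,14-diacetoxy-2-(diphenoxyphosphoryl)-6-(methoxycarbonyl)-15-[(4-methoxybenzyl)oxy]-12-methyl-9-(propan-2-yl)pentadeca-5,9,11-trienoate | COc1ccc(COC[C@H](OC(C)=O)C/C(C)=C/C=C(/C(C)C)C[C@@H](OC(C)=O)/C(C(=O)OC)=C/CCC(P(=O)(Oc2ccccc2)Oc2ccccc2)C(=O)OC)cc1 | intermediate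
24 | methyl (5Z,7R,9E,11S,12S,14R)-7,14-diacetoxy-2-(diphenoxyphosphoryl)-11,12-epoxy-6-(methoxycarbonyl)-15-[(4-methoxybenzyl)oxy]-12-methyl-9-(propan-2-yl)pentadeca-5,9-dienoate | COc1ccc(COC[C@H](OC(C)=O)C[C@]2(C)O[C@H]2/C=C(/C(C)C)C[C@@H](OC(C)=O)/C(C(=O)OC)=C/CCC(P(=O)(Oc3ccccc3)Oc3ccccc3)C(=O)OC)cc1 | intermediate
25 | methyl (5Z,7R,9E,11S,12S,14R)-7,14-diacetoxy-2-(diphenoxyphosphoryl)-11,12-epoxy-15-hydroxy-6-(methoxycarbonyl)-12-methyl-9-(propan-2-yl)pentadeca-5,9-dienoate | OC[C@H](OC(C)=O)C[C@]1(C)O[C@H]1/C=C(/C(C)C)C[C@@H](OC(C)=O)/C(C(=O)OC)=C/CCC(P(=O)(Oc1ccccc1)Oc1ccccc1)C(=O)OC | intermediate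
26 | methyl (5Z,7R,9E,11S,12S,14R)-7,14-diacetoxy-2-(diphenoxyphosphoryl)-11,12-epoxy-6-(methoxycarbonyl)-12-methyl-15-oxo-9-(propan-2-yl)pentadeca-5,9-dienoate | O=C[C@H](OC(C)=O)C[C@]1(C)O[C@H]1/C=C(/C(C)C)C[C@@H](OC(C)=O)/C(C(=O)OC)=C/CCC(P(=O)(Oc1ccccc1)Oc1ccccc1)C(=O)OC | intermediate
27 | dimethyl (1Z,3R,5S,6S,7E,10R,11Z)-3,10-diacetoxy-5,6-epoxy-5-methyl-8-(propan-2-yl)cyclotetradeca-1,7,11-triene-1,11-dicarboxylate (ring numbering as defined above) | COC(=O)/C1=C\[C@H](OC(C)=O)C[C@]2(C)O[C@H]2/C=C(/C(C)C)C[C@@H](OC(C)=O)/C(C(=O)OC)=C/CC1 | target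

**Step count and risks**
Total: 15 steps. Longest linear sequence: 11 steps (5, 6, 7, 8, 9, 10, 11, 12, 13, 14, 15).

The three steps most likely to fail:

Step 4 (the new catalytic enantioselective 1,2-shift). The risk is a fast uncatalysed migration of the alkenyl group and therefore low ee. The fallback uses known auxiliary control. It sets out from bromide 5 and comes back to the route at 20. Grignard reagent 6 is quenched with (4S,5S)-4,5-dicyclohexyl-2-isopropoxy-1,3,2-dioxaborolane to give the (S,S)-DICHED alkenylboronate F1. LiCHCl2 at −100 °C gives the dichloromethyl ate complex F2, which rearranges with ZnCl2 on warming, under control of the diol, to the (R)-α-chloro boronate F3; this sense of induction for the (S,S)-diol is quoted from the established Matteson rule and should be confirmed on F3. F3 replaces 9 in step 8: alkenyllithium 17 adds to give the ate complex F4, the 1,2-shift gives the bis-allylic DICHED boronate F5, and allylboration of 15 gives 20.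

Step 8 (four events in one flask). The risks are allylboration through the wrong terminus of the bis-allylic boronate, a 1,3-boron shift, and the acidic phosphonate of 15. The fallback separates the events. It sets out from 7, 4 and 15 and comes back to the route at 22. Boronate 7 is homologated as in step 4, but with the mirror-image catalyst, to the (S)-α-chloroallyl boronate F6. F6 and 15 are simply mixed (THF, −78 °C → rt); a chair allylboration with axial chlorine gives the chloroalkenyl propargylic alcohol F7 with C10 (R) and chlorine cis to C9. Iodide 4 is converted by Miyaura borylation (B2pin2, PdCl2(dppf), KOAc) into the alkenyl pinacol boronate F8. Suzuki–Miyaura coupling of F7 with F8 (Pd(OAc)2/SPhos, K3PO4) gives the dienynediol F9. The conditions of step 9 give the stannane F10, and those of step 10 give 22.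

Step 12 (site and face selectivity of the diene epoxidation, and base sensitivity of the phosphonate). The fallback replaces reagent control by hydroxyl direction. It sets out from 22 and comes back to the route at 24. The less hindered C3 hydroxyl of 22 is silylated selectively (TESCl, imidazole, −40 °C) to the mono-TES ether F11. Acetylation gives the C10 acetate F12, and PPTS in MeOH frees the homoallylic C3 alcohol F13. Vanadium-catalysed directed epoxidation (VO(OiPr)3, chiral bis-hydroxamic acid ligand chosen for the 5S,6S face, cumene hydroperoxide) acts only on the C5=C6 alkene and gives the epoxy alcohol F14. Acetylation of F14 gives 24.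

**Further compounds**
F1 | step 4 | (4S,5S)-4,5-dicyclohexyl-2-(3-methylbut-1-en-2-yl)-1,3,2-dioxaborolane | C=C(C(C)C)B1O[C@@H](C2CCCCC2)[C@H](C2CCCCC2)O1
F2 | step 4 | lithium (dichloromethyl)(3-methylbut-1-en-2-yl)[(S,S)-DICHED]borate | [Li+].C=C(C(C)C)[B-]1(C(Cl)Cl)O[C@@H](C2CCCCC2)[C@H](C2CCCCC2)O1
F3 | step 4 | (4S,5S)-2-[(1R)-1-chloro-3-methyl-2-methylidenebutyl]-4,5-dicyclohexyl-1,3,2-dioxaborolane | C=C(C(C)C)[C@H](Cl)B1O[C@@H](C2CCCCC2)[C@H](C2CCCCC2)O1
F4 | step 4 | lithium ate complex of F3 and alkenyllithium 17 | [Li+].COc1ccc(COC[C@H](O[Si](C)(C)C)C/C(C)=C/[B-]2([C@@H](Cl)C(=C)C(C)C)O[C@@H](C3CCCCC3)[C@H](C3CCCCC3)O2)cc1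
F5 | step 4 | (4S,5S)-DICHED analogue of bis-allylic boronate 19 | COc1ccc(COC[C@H](O[Si](C)(C)C)C/C(C)=C/[C@@H](B2O[C@@H](C3CCCCC3)[C@H](C3CCCCC3)O2)C(=C)C(C)C)cc1
F6 | step 8 | 2-[(1S)-1-chloro-3-methyl-2-methylidenebutyl]-4,4,5,5-tetramethyl-1,3,2-dioxaborolane | C=C(C(C)C)[C@@H](Cl)B1OC(C)(C)C(C)(C)O1
F7 | step 8 | methyl (7R,9E)-10-chloro-2-(diphenoxyphosphoryl)-7-hydroxy-9-(propan-2-yl)dec-9-en-5-ynoate | Cl/C=C(/C(C)C)C[C@@H](O)C#CCCC(P(=O)(Oc1ccccc1)Oc1ccccc1)C(=O)OC
F8 | step 8 | (2R,4E)-1-[(4-methoxybenzyl)oxy]-4-methyl-5-(4,4,5,5-tetramethyl-1,3,2-dioxaborolan-2-yl)pent-4-en-2-ol | COc1ccc(COC[C@H](O)C/C(C)=C/B2OC(C)(C)C(C)(C)O2)cc1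
F9 | step 8 | methyl (7R,9E,11E,14R)-2-(diphenoxyphosphoryl)-7,14-dihydroxy-15-[(4-methoxybenzyl)oxy]-12-methyl-9-(propan-2-yl)pentadeca-9,11-dien-5-ynoate | COc1ccc(COC[C@H](O)C/C(C)=C/C=C(/C(C)C)C[C@@H](O)C#CCCC(P(=O)(Oc2ccccc2)Oc2ccccc2)C(=O)OC)cc1
F10 | step 8 | methyl (5Z,7R,9E,11E,14R)-2-(diphenoxyphosphoryl)-7,14-dihydroxy-15-[(4-methoxybenzyl)oxy]-12-methyl-9-(propan-2-yl)-6-(tributylstannyl)pentadeca-5,9,11-trienoate | COc1ccc(COC[C@H](O)C/C(C)=C/C=C(/C(C)C)C[C@@H](O)/C(=C/CCC(P(=O)(Oc2ccccc2)Oc2ccccc2)C(=O)OC)[Sn](CCCC)(CCCC)CCCC)cc1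
F11 | step 12 | 14-O-triethylsilyl ether of 22 | COc1ccc(COC[C@H](O[Si](CC)(CC)CC)C/C(C)=C/C=C(/C(C)C)C[C@@H](O)/C(C(=O)OC)=C/CCC(P(=O)(Oc2ccccc2)Oc2ccccc2)C(=O)OC)cc1
F12 | step 12 | 7-O-acetyl-14-O-triethylsilyl derivative of 22 | COc1ccc(COC[C@H](O[Si](CC)(CC)CC)C/C(C)=C/C=C(/C(C)C)C[C@@H](OC(C)=O)/C(C(=O)OC)=C/CCC(P(=O)(Oc2ccccc2)Oc2ccccc2)C(=O)OC)cc1
F13 | step 12 | 7-O-acetyl derivative of 22 (free 14-hydroxyl) | COc1ccc(COC[C@H](O)C/C(C)=C/C=C(/C(C)C)C[C@@H](OC(C)=O)/C(C(=O)OC)=C/CCC(P(=O)(Oc2ccccc2)Oc2ccccc2)C(=O)OC)cc1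
F14 | step 12 | 14-O-deacetyl derivative of 24 ((11S,12S)-epoxy alcohol) | COc1ccc(COC[C@H](O)C[C@]2(C)O[C@H]2/C=C(/C(C)C)C[C@@H](OC(C)=O)/C(C(=O)OC)=C/CCC(P(=O)(Oc3ccccc3)Oc3ccccc3)C(=O)OC)cc1
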